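**Retrosynthetic overview**

1. Target: (2R)-5,8-dihydroxy-2-[(12Z)-heptadec-12-enyl]chroman-4-one. Ring A is the benzene ring (C4a, C5–C8, C8a) and ring B the pyranone ring (O1, C2, C3, C4, C4a, C8a). Ring B is closed last, at the O1–C8a bond, by oxidation of the open-chain hydroquinone 13.
2. Enabling feature: the para-related hydroxyls at C5 and C8 make ring A a masked p-benzoquinone. In that quinone C8a (still C–H) is the β-carbon of both the C5 carbonyl and the C4 ketone, so the C2 hydroxyl adds there and tautomerisation returns the hydroquinone. The arene therefore needs only two oxygens; O1 comes from the side chain.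
3. 13 is disconnected at C3–C4: a lithiated aryl dithiane (C4 as acyl anion; temporary dithiane ring, MOM-protected phenols) plus the terminal (R)-epoxide 6.
4. 6 comes from (R)-epichlorohydrin (source of C2; its C–O bond is never broken) and the Grignard reagent of commercial (Z)-hexadec-11-en-1-ol (Z-alkene bought).
5. Ring order: ring A is bought (2,5-dihydroxybenzaldehyde); the temporary dithiane ring is made in step 3 and cleaved in step 6; ring B is formed last, in step 8.

Key step: step 8

Remark: (11Z)-hexadec-11-en-1-ol (pheromone-grade, geometrically pure) and (R)-epichlorohydrin are taken as commercial. Atom numbers C2, C3, C4, C8a refer to the chromanone numbering of the target.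

**Route**

Step 1
Reactants: 1 (11Z)-hexadec-11-en-1-ol
Product: 2 (5Z)-16-bromohexadec-5-ene
Conditions: CBr4, PPh3, CH2Cl2, 0 °C to rt
Reagents that add atoms: carbon tetrabromide, BrC(Br)(Br)Br
Why: Appel reaction, in which the alkoxyphosphonium salt is displaced by bromide in an SN2 step under neutral conditions that leave the remote Z-alkene untouched.

Step 2
Reactants: 2 (5Z)-16-bromohexadec-5-ene; 3 (R)-epichlorohydrin
Product: 6 (2R)-2-[(12Z)-heptadec-12-en-1-yl]oxirane, via Grignard reagent 4 (not isolated), via chlorohydrin 5 (not isolated)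
Conditions: Mg, THF, rt; CuI (10 mol%), 3, −40 to 0 °C; H2O; crude 5, powdered NaOH, Et2O, rt
Reagents that add atoms: none
Why: Grignard formation, copper-catalysed opening of the epoxide at its unsubstituted carbon (faster than chloride displacement at low temperature) and intramolecular Williamson closure of the chlorohydrin; the stereocentre of 3 is never a reacting atom, so 6 should be (R).

Step 3
Reactants: 7 2,5-dihydroxybenzaldehyde
Product: 8 2-(1,3-dithian-2-yl)benzene-1,4-diol
Conditions: HS(CH2)3SH, BF3·OEt2 (cat.), CH2Cl2/THF, 0 °C to rt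
Reagents that add atoms: propane-1,3-dithiol, SCCCS
Why: Lewis acid-catalysed dithioacetalisation of the aldehyde, which tolerates free phenols and installs the temporary dithiane ring needed for acyl-anion (umpolung) reactivity.

Step 4
Reactants: 8 2-(1,3-dithian-2-yl)benzene-1,4-diol
Product: 9 2-[2,5-bis(methoxymethoxy)phenyl]-1,3-dithiane
Conditions: NaH, DMF, 0 °C; MOMCl, 0 °C to rt
Reagents that add atoms: chloromethyl methyl ether, COCCl
Why: Williamson O-alkylation of both phenoxides; the MOM acetals survive n-BuLi, and the much less acidic dithiane C–H is not touched by NaH.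

Step 5
Reactants: 9 2-[2,5-bis(methoxymethoxy)phenyl]-1,3-dithiane; 6 (2R)-2-[(12Z)-heptadec-12-en-1-yl]oxirane
Product: 11 (2R,14Z)-1-{2-[2,5-bis(methoxymethoxy)phenyl]-1,3-dithian-2-yl}nonadec-14-en-2-ol, via lithiated dithiane 10 (not isolated)
Conditions: n-BuLi, THF, −30 °C; 6, DMPU, −30 to 0 °C; H2O
Reagents that add atoms: none
Why: Corey–Seebach umpolung alkylation, in which the aryl-stabilised dithiane anion opens the terminal epoxide by SN2 attack at the unsubstituted carbon and forms the future C3–C4 bond; the carbinol carbon (future C2) is not a reacting atom and stays (R).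

Step 6
Reactants: 11 (2R,14Z)-1-{2-[2,5-bis(methoxymethoxy)phenyl]-1,3-dithian-2-yl}nonadec-14-en-2-ol
Product: 12 (3R,15Z)-1-[2,5-bis(methoxymethoxy)phenyl]-3-hydroxyicos-15-en-1-one
Conditions: MeI, CaCO3, MeCN/H2O (9:1), 45 °C
Reagents that add atoms: water, O
Why: Alkylative dethioacetalisation (S-methylation, opening to an aryl-stabilised thionium ion, hydrolysis) under buffered, non-oxidising conditions that should leave the MOM ethers, the β-hydroxy ketone and the Z-alkene unchanged.

Step 7
Reactants: 12 (3R,15Z)-1-[2,5-bis(methoxymethoxy)phenyl]-3-hydroxyicos-15-en-1-one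
Product: 13 (3R,15Z)-1-(2,5-dihydroxyphenyl)-3-hydroxyicos-15-en-1-one
Conditions: HCl (1.25 M in MeOH), 0 °C to rt
Reagents that add atoms: none
Why: Acid-catalysed transacetalisation of the two phenolic MOM ethers to methanol, which should proceed at room temperature, well below the conditions needed to dehydrate the β-hydroxy ketone.

Step 8
Reactants: 13 (3R,15Z)-1-(2,5-dihydroxyphenyl)-3-hydroxyicos-15-en-1-one
Product: 16 (2R)-5,8-dihydroxy-2-[(12Z)-heptadec-12-en-1-yl]-2,3-dihydro-4H-chromen-4-one, via acylquinone 14 (not isolated), via chromanetrione 15 (not isolated)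
Conditions: Ag2O (3 equiv), Na2SO4, Et2O, rt, dark; filter; aq Na2S2O4, EtOAc, rt
Reagents that add atoms: none
Why: Ag2O dehydrogenates the hydroquinone to acylquinone 14, in which the ring C–H carbon next to the acyl-bearing carbon (the future C8a) is the β-carbon of both the ring enone and the side-chain ketone; the C3 hydroxyl adds to it (intramolecular oxa-Michael addition) and enolisation of the adduct restores the aromatic hydroquinone, so the aryl C–O bond of ring B is made by a net C–H/O–H dehydrogenative coupling. The closest known reaction types are the regioselective addition of heteroatom nucleophiles to C3 of 2-acyl-1,4-benzoquinones and the oxidative cyclisation of hydroxyalkyl hydroquinones through their quinones. Ring B closes in a 6-endo-trig mode, the three-atom tether (C4, C3, C2) allowing no other unstrained ring, and the irreversible re-aromatisation makes this conjugate addition the sink over reversible 1,2-addition to a quinone carbonyl. Because the first-formed alkoxy hydroquinone is more easily oxidised than 13, excess Ag2O is used to funnel all material to trione 15, which dithionite then reduces back to 16. No stereocentre is formed: C2 arrives from 6 with its C–O bond intact, and the neutral, base-free medium should avoid retro-oxa-Michael ring opening. The selectivity needed is oxidation of the hydroquinone beside a secondary alcohol and a Z-alkene, which Ag2O and Na2S2O4 should both respect.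

**Compound list**

1 | (11Z)-hexadec-11-en-1-ol | CCCC/C=C\CCCCCCCCCCO | starting material
2 | (5Z)-16-bromohexadec-5-ene | CCCC/C=C\CCCCCCCCCCBr | intermediate
3 | (R)-epichlorohydrin, (2R)-2-(chloromethyl)oxirane | ClC[C@H]1CO1 | starting material
4 | [(11Z)-hexadec-11-en-1-yl]magnesium bromide | CCCC/C=C\CCCCCCCCCC[Mg]Br | intermediate
5 | (2R,14Z)-1-chlorononadec-14-en-2-ol | ClC[C@H](O)CCCCCCCCCCC/C=C\CCCC | intermediate
6 | (2R)-2-[(12Z)-heptadec-12-en-1-yl]oxirane | C1[C@H](O1)CCCCCCCCCCC/C=C\CCCC | intermediate
7 | 2,5-dihydroxybenzaldehyde | O=Cc1cc(O)ccc1O | starting material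
8 | 2-(1,3-dithian-2-yl)benzene-1,4-diol | Oc1ccc(O)c(c1)C1SCCCS1 | intermediate
9 | 2-[2,5-bis(methoxymethoxy)phenyl]-1,3-dithiane | COCOc1ccc(OCOC)c(c1)C1SCCCS1 | intermediate
10 | {2-[2,5-bis(methoxymethoxy)phenyl]-1,3-dithian-2-yl}lithium | [Li]C1(SCCCS1)c1cc(OCOC)ccc1OCOC | intermediate
11 | (2R,14Z)-1-{2-[2,5-bis(methoxymethoxy)phenyl]-1,3-dithian-2-yl}nonadec-14-en-2-ol | COCOc1ccc(OCOC)c(c1)C1(SCCCS1)C[C@H](O)CCCCCCCCCCC/C=C\CCCC | intermediate
12 | (3R,15Z)-1-[2,5-bis(methoxymethoxy)phenyl]-3-hydroxyicos-15-en-1-one | COCOc1ccc(OCOC)c(c1)C(=O)C[C@H](O)CCCCCCCCCCC/C=C\CCCC | intermediate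
13 | (3R,15Z)-1-(2,5-dihydroxyphenyl)-3-hydroxyicos-15-en-1-one | Oc1ccc(O)c(c1)C(=O)C[C@H](O)CCCCCCCCCCC/C=C\CCCC | intermediate
14 | 2-[(3R,15Z)-3-hydroxyicos-15-enoyl]cyclohexa-2,5-diene-1,4-dione | O=C1C=CC(=O)C(=C1)C(=O)C[C@H](O)CCCCCCCCCCC/C=C\CCCC | intermediate
15 | (2R)-2-[(12Z)-heptadec-12-en-1-yl]-2,3-dihydro-4H-chromene-4,5,8-trione | CCCC/C=C\CCCCCCCCCCC[C@@H]1CC(=O)C2=C(O1)C(=O)C=CC2=O | intermediate
16 | (2R)-5,8-dihydroxy-2-[(12Z)-heptadec-12-en-1-yl]-2,3-dihydro-4H-chromen-4-one | CCCC/C=C\CCCCCCCCCCC[C@@H]1CC(=O)c2c(O)ccc(O)c2O1 | target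

**Step count**

Total steps: 8. Longest linear sequence: 6 (steps 1, 2, 5, 6, 7, 8; the arene branch, steps 3, 4, 5, 6, 7, 8, is equally long).

**Steps most likely to fail, with fallbacks**

Step 8. The conjugate addition of the neutral secondary hydroxyl may be too slow, so that intermolecular redox exchange, loss of water from the side chain and decay of the electron-poor quinones take over. The fallback sets out from 13 and comes back to the route at 15. 13 is oxidised with Ag2O (1.1 equiv) and the filtered solution of 14 is treated at once with dry HCl in Et2O at 0 °C. Chloride, a much faster nucleophile, adds to the same doubly activated carbon (hydrochlorination of an acylquinone) to give (3R,15Z)-1-(2-chloro-3,6-dihydroxyphenyl)-3-hydroxyicos-15-en-1-one F1. Re-oxidation with Ag2O gives 2-chloro-3-[(3R,15Z)-3-hydroxyicos-15-enoyl]cyclohexa-2,5-diene-1,4-dione F2. In F2 the hydroxyl displaces chloride by addition–elimination at the quinone (NaHCO3, MeCN, rt), a redox-neutral ring closure with no oxidant present beside the product. This gives 15, which is reduced with aq Na2S2O4 to 16 as in step 8.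

Step 5. Opening of the long-chain epoxide by the ortho-substituted aryl dithiane anion may be sluggish, with proton transfer and decay of the anion on warming. The fallback reverses the order of the two epoxide openings; it sets out from 9 (as 10) and from 2 (as 4) and comes back at 11. Anion 10 is reacted with (S)-epichlorohydrin (ClC[C@@H]1CO1), the smallest and most reactive epoxide, at −78 to −30 °C to give, as its lithium alkoxide, (2S)-1-chloro-3-{2-[2,5-bis(methoxymethoxy)phenyl]-1,3-dithian-2-yl}propan-2-ol F3. On warming this closes to (2S)-2-({2-[2,5-bis(methoxymethoxy)phenyl]-1,3-dithian-2-yl}methyl)oxirane F4. Copper-catalysed opening of F4 with Grignard reagent 4 (CuI cat., THF, −40 °C) at the unsubstituted carbon should then give 11. Because the two termini of the C3 unit are used in the opposite order, the (S)-reagent leads to the same (R)-carbinol.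

Step 7. Acid may dehydrate the β-hydroxy ketone during MOM cleavage, and the resulting enone could cyclise onto the ortho phenol without stereocontrol. The fallback swaps the order of the two unmaskings so that acid meets the carbonyl only in its dithiane form; it sets out from 11 and comes back at 13. 11 is treated with HCl in MeOH (rt) to give 2-{2-[(2R,14Z)-2-hydroxynonadec-14-en-1-yl]-1,3-dithian-2-yl}benzene-1,4-diol F5. Neutral alkylative hydrolysis of F5 (MeI, CaCO3, MeCN/H2O, 45 °C) then releases 13 directly.

**Further compounds**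

F1 | step 8 | (3R,15Z)-1-(2-chloro-3,6-dihydroxyphenyl)-3-hydroxyicos-15-en-1-one | Oc1ccc(O)c(Cl)c1C(=O)C[C@H](O)CCCCCCCCCCC/C=C\CCCC
F2 | step 8 | 2-chloro-3-[(3R,15Z)-3-hydroxyicos-15-enoyl]cyclohexa-2,5-diene-1,4-dione | O=C1C=CC(=O)C(C(=O)C[C@H](O)CCCCCCCCCCC/C=C\CCCC)=C1Cl
F3 | step 5 | (2S)-1-chloro-3-{2-[2,5-bis(methoxymethoxy)phenyl]-1,3-dithian-2-yl}propan-2-ol | ClC[C@@H](O)CC1(SCCCS1)c1cc(OCOC)ccc1OCOC
F4 | step 5 | (2S)-2-({2-[2,5-bis(methoxymethoxy)phenyl]-1,3-dithian-2-yl}methyl)oxirane | C1[C@@H](O1)CC1(SCCCS1)c1cc(OCOC)ccc1OCOC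
F5 | step 7 | 2-{2-[(2R,14Z)-2-hydroxynonadec-14-en-1-yl]-1,3-dithian-2-yl}benzene-1,4-diol | Oc1ccc(O)c(c1)C1(SCCCS1)C[C@H](O)CCCCCCCCCCC/C=C\CCCC
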